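**Retrosynthetic overview**
- The OH and OOH groups come from two successive vinylogous acyl substitutions (HO− first, then HOO−) on 2,5-dibromo-3,6-bis(5-prenylindol-3-yl)-1,4-benzoquinone.
- That dibromide comes from bromanil plus two molecules of 2-ethynyl-4-prenylaniline. One flask performs a double gold-catalysed 5-endo-dig hydroamination and a double C3 addition–elimination, closing both pyrrole rings and making both indole–quinone bonds.
- 2-Ethynyl-4-prenylaniline comes from 4-bromo-2-iodoaniline by site-selective Sonogashira coupling at C–I, then Stille prenylation at C–Br.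
- Ring order: the two benzene rings and the quinone ring are bought. The two pyrrole rings form together in step 3, and no ring forms afterwards.

Assumption: the target SMILES has no stereocentre and no E/Z-stereogenic alkene (each prenyl alkene ends in two methyl groups). The compound is therefore achiral, needs no stereocontrol, and its SMILES carries no stereodescriptors.

**Step 1**
Reactants: 1 4-bromo-2-iodoaniline; 2 ethynyl(trimethyl)silane
Product: 3 4-bromo-2-[(trimethylsilyl)ethynyl]aniline
Conditions: PdCl2(PPh3)2 (2 mol %), CuI (4 mol %), Et3N, THF, rt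
Reagents that add atoms: none
Why: Sonogashira coupling, in which zerovalent palladium inserts into C–I far faster than into C–Br at rt, so only the position ortho to NH2 is alkynylated, the bromide is kept for step 2, and no stereocentre is formed.

**Step 2**
Reactants: 3 4-bromo-2-[(trimethylsilyl)ethynyl]aniline; 4 tributyl(3-methylbut-2-en-1-yl)stannane
Product: 6 2-ethynyl-4-(3-methylbut-2-en-1-yl)aniline, via silylalkyne 5 (not isolated)
Conditions: Pd(PPh3)4 (5 mol %), DMF, 100 °C; then rt, K2CO3 (1.5 equiv), MeOH
Reagents that add atoms: none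
Why: Stille coupling of the remaining aryl bromide, with reductive elimination at the unsubstituted CH2 terminus of the allyl-palladium species giving the linear prenyl arene, followed in the same flask by K2CO3/MeOH protodesilylation of the alkynylsilane; the free NH2 tolerates both stages and no stereocentre is formed.

**Step 3 (key step)**
Reactants: 6 2-ethynyl-4-(3-methylbut-2-en-1-yl)aniline (2.2 equiv); 7 tetrabromo-1,4-benzoquinone (bromanil, 1 equiv)
Product: 9 2,5-dibromo-3,6-bis[5-(3-methylbut-2-en-1-yl)-1H-indol-3-yl]cyclohexa-2,5-diene-1,4-dione, via 5-prenylindole 8 (not isolated)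
Conditions: 6, NaAuCl4·2H2O (3 mol %), MeCN (0.1 M), 40 °C until 6 is consumed; then 0 °C, Cs2CO3 (2.2 equiv), 7, warm to rt, N2, dark
Reagents that add atoms: none
Why: Proposed new method: trivalent gold π-activates the terminal alkyne of 6 for 5-endo-dig anti-aminoauration and protodeauration (gold-catalysed alkyne hydroamination, well known for free 2-alkynylanilines), so every quinone-reactive NH2 group has become indole 8 before 7 is added, after which two molecules of 8 attack 7 through C3 in a Cs2CO3-buffered vinylogous addition–elimination (known for simple NH-indoles and bromanil), the first indolyl group at C2 donating into the C4 carbonyl so that the second attack uses the C1 carbonyl as acceptor and lands at C5; the closest known reaction type is the one-flask gold-catalysed cyclisation/C3 conjugate addition of 2-alkynylanilines to enones, and the operation closes both pyrrole rings and makes two C–N and two C–C bonds without creating a stereocentre.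

**Step 4**
Reactants: 9 2,5-dibromo-3,6-bis[5-(3-methylbut-2-en-1-yl)-1H-indol-3-yl]cyclohexa-2,5-diene-1,4-dione
Product: 11 hydroperoxycochliodinol, via bromohydroxyquinone 10 (not isolated)
Conditions: 1 M aq NaOH (2.1 equiv), THF, 0 °C to rt until 9 is consumed; then 0 °C, 30% aq H2O2 (10 equiv), 1 M aq NaOH (2 equiv), 30 min; cold 0.5 M HCl to pH 3, EtOAc extraction, water washes only (no reductive quench)
Reagents that add atoms: sodium hydroxide [Na+].[OH-]; hydrogen peroxide OO
Why: Proposed new method: two consecutive vinylogous acyl substitutions at the C–Br carbons (the addition–elimination type used to hydrolyse halo-bis(indolyl)quinones) are separated by charge control, because the first HO− displacement gives the hydroxyquinone anion of 10, which resists further HO− at or below rt, whereas excess H2O2 (pKa 11.6) then turns the remaining base into the α-effect nucleophile HOO−, which adds at the last C–Br carbon and expels bromide far faster than the enolate could close an epoxide by loss of HO−; the closest known reaction type is perhydrolysis of acyl halides and activated esters to peroxy acids with alkaline H2O2, the unactivated prenyl alkenes and the indoles are inert to nucleophilic peroxide, and no stereocentre is formed.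

**Compound list**
1 | 4-bromo-2-iodoaniline | Nc1ccc(Br)cc1I | starting material
2 | ethynyl(trimethyl)silane | C#C[Si](C)(C)C | starting material
3 | 4-bromo-2-[(trimethylsilyl)ethynyl]aniline | Nc1ccc(Br)cc1C#C[Si](C)(C)C | intermediate
4 | tributyl(3-methylbut-2-en-1-yl)stannane | CCCC[Sn](CCCC)(CCCC)CC=C(C)C | starting material
5 | 4-(3-methylbut-2-en-1-yl)-2-[(trimethylsilyl)ethynyl]aniline | CC(C)=CCc1ccc(N)c(C#C[Si](C)(C)C)c1 | intermediate
6 | 2-ethynyl-4-(3-methylbut-2-en-1-yl)aniline | CC(C)=CCc1ccc(N)c(C#C)c1 | intermediate
7 | tetrabromo-1,4-benzoquinone (bromanil) | O=C1C(Br)=C(Br)C(=O)C(Br)=C1Br | starting material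
8 | 5-(3-methylbut-2-en-1-yl)-1H-indole | CC(C)=CCc1ccc2[nH]ccc2c1 | intermediate
9 | 2,5-dibromo-3,6-bis[5-(3-methylbut-2-en-1-yl)-1H-indol-3-yl]cyclohexa-2,5-diene-1,4-dione | CC(C)=CCc1ccc2[nH]cc(C3=C(Br)C(=O)C(c4c[nH]c5ccc(CC=C(C)C)cc45)=C(Br)C3=O)c2c1 | intermediate
10 | 2-bromo-5-hydroxy-3,6-bis[5-(3-methylbut-2-en-1-yl)-1H-indol-3-yl]cyclohexa-2,5-diene-1,4-dione | CC(C)=CCc1ccc2[nH]cc(C3=C(O)C(=O)C(c4c[nH]c5ccc(CC=C(C)C)cc45)=C(Br)C3=O)c2c1 | intermediate
11 | hydroperoxycochliodinol, 2-hydroperoxy-5-hydroxy-3,6-bis[5-(3-methylbut-2-en-1-yl)-1H-indol-3-yl]cyclohexa-2,5-diene-1,4-dione | CC(C)=CCc1ccc2[nH]cc(C3=C(O)C(=O)C(c4c[nH]c5ccc(CC=C(C)C)cc45)=C(OO)C3=O)c2c1 | target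

**Totals**
Total step count: 4. Longest linear sequence: 4 (1 → 3 → 6 → 9 → 11).

**Steps most likely to fail**

Step 4 carries the highest risk.
- Risk: HOO− may be too slow on the anion of 10. The peroxy anion of 11 may also fragment in base, either by attack on the neighbouring carbonyl with ring cleavage or by loss of O2 to give cochliodinol.
- Fallback: it sets out from 9 and returns at 11. The peroxide is brought in masked, and before the hydroxyl group.
- 2-Hydroperoxy-2-methoxypropane F1 is made by ozonolysis of 2,3-dimethylbut-2-ene in MeOH. With Cs2CO3 in DMF at 0 °C it displaces one bromide of the neutral, fully electrophilic 9 to give the bromo peroxyketal F2.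
- Because F2 is still uncharged, aqueous NaOH in THF at rt replaces the second bromide easily and gives the hydroxy peroxyketal F3. The peroxyketal has no acidic O–O–H and tolerates this base.
- AcOH/THF/H2O at rt then cleaves the ketal and releases 11, so the free hydroperoxide never meets base.

Step 3 is the second risk.
- Risk: the bromanil stage may give N-attack, some 2,6-isomer, or electron-transfer oxidation of 8.
- Fallback: it sets out from 6 and returns at 9. It replaces substitution by conjugate addition and dehydrogenation on a quinone whose substitution pattern fixes the regiochemistry.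
- 6 is cyclised to 8 with the same gold salt. Commercial 2,5-dibromo-1,4-benzoquinone and AcOH in THF are then added, so that 8 adds at the free C3–H position to give the mono(indolyl)hydroquinone F4.
- DDQ oxidises F4 to the mono(indolyl)quinone F5.
- A second molecule of 8 adds at the only remaining C–H position to give the bis(indolyl)hydroquinone F6, and DDQ oxidises it to 9.

Step 2 is the third risk.
- Risk: the coupling may give α/γ (prenyl versus reverse-prenyl) mixtures, or react sluggishly with the electron-rich bromide.
- Fallback: it sets out from 3 and returns at 5.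
- Stille coupling of 3 with allyltributylstannane, a symmetrical allyl group with no regiochemical question, gives 4-allyl-2-[(trimethylsilyl)ethynyl]aniline F7.
- Cross-metathesis of F7 with excess 2-methylbut-2-ene (second-generation Grubbs catalyst, CH2Cl2, 40 °C) turns the allyl group into the prenyl group of 5.
- 5 is desilylated with K2CO3/MeOH to 6 as in the main route.

**Further compounds**
F1 | step 4 | 2-hydroperoxy-2-methoxypropane | COC(C)(C)OO
F2 | step 4 | 2-bromo-5-[(2-methoxypropan-2-yl)peroxy]-3,6-bis[5-(3-methylbut-2-en-1-yl)-1H-indol-3-yl]cyclohexa-2,5-diene-1,4-dione | CC(C)=CCc1ccc2[nH]cc(C3=C(Br)C(=O)C(c4c[nH]c5ccc(CC=C(C)C)cc45)=C(OOC(C)(C)OC)C3=O)c2c1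
F3 | step 4 | 2-hydroxy-5-[(2-methoxypropan-2-yl)peroxy]-3,6-bis[5-(3-methylbut-2-en-1-yl)-1H-indol-3-yl]cyclohexa-2,5-diene-1,4-dione | CC(C)=CCc1ccc2[nH]cc(C3=C(O)C(=O)C(c4c[nH]c5ccc(CC=C(C)C)cc45)=C(OOC(C)(C)OC)C3=O)c2c1
F4 | step 3 | 2,5-dibromo-3-[5-(3-methylbut-2-en-1-yl)-1H-indol-3-yl]benzene-1,4-diol | CC(C)=CCc1ccc2[nH]cc(-c3c(O)c(Br)cc(O)c3Br)c2c1
F5 | step 3 | 2,5-dibromo-3-[5-(3-methylbut-2-en-1-yl)-1H-indol-3-yl]cyclohexa-2,5-diene-1,4-dione | CC(C)=CCc1ccc2[nH]cc(C3=C(Br)C(=O)C=C(Br)C3=O)c2c1
F6 | step 3 | 2,5-dibromo-3,6-bis[5-(3-methylbut-2-en-1-yl)-1H-indol-3-yl]benzene-1,4-diol | CC(C)=CCc1ccc2[nH]cc(-c3c(O)c(Br)c(-c4c[nH]c5ccc(CC=C(C)C)cc45)c(O)c3Br)c2c1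
F7 | step 2 | 4-allyl-2-[(trimethylsilyl)ethynyl]aniline | C=CCc1ccc(N)c(C#C[Si](C)(C)C)c1
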